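Percent of the X charged is the unit to watch with care when repeating this run: zeta and theta look alike in it and differ in molar G.

common to all: L 85 mM (held)
- zeta: X 0.27 M; run made earlier
- theta: X 0.60 M; run made earlier
- flask: X 0.40 M; time 30 h

| zeta: time / h | zeta: G / % | theta: time / h | theta: G / % |
|---|---|---|---|
| 2.50 | 5 | 6.00 | 9 |
| 8.00 | 8 | 12.0 | 8 |
| 12.0 | 11 | 20.0 | 12 |
| 20.0 | 14 | 25.0 | 12 |
| 30.0 | 14 | 30.0 | 13 |
| 40.0 | 19 | 40.0 | 14 |

(readings scatter by 2 percentage points)

- G at 30 h, in percent of the X charged
- the change that raises the amount of G at 30 h, in percent of the X charged most ("none" if none brings more than 2 percentage points) (north-east / west / none)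
- amount of G at 30 h, in percent of the X charged, after west

- at the start none of L is in solution

- north-east: doubling the saturation concentration of L, all else as stated
- west: doubling the transfer coefficient of L, all else as stated

What do the late readings say? Zeta's readings at 20.0 h, 30.0 h and 40.0 h average 15.7 %, and theta's at the same times average 13.0 %.

Why a mean? One reading scatters by 2 percentage points, while a mean of 3 scatters by less, 1.2 points.

And in molar terms? These means read as 0.0423 M of G in zeta and 0.0780 M in theta, more than in zeta.

How do you carry this to the new flask? I work with the share of the charge not yet G. Minus its logarithm, divided by the time, is an apparent pseudo-first-order constant: 0.00568 h⁻¹ in zeta and 0.00464 h⁻¹ in theta. That gives 0.253, the charge slope: the logarithm of the ratio of the two constants over the logarithm of the ratio of the two charges.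

But the curves bend, so is the constant not false? Taken across time, yes: zeta's first reading gives 0.0205 h⁻¹, faster than its late 0.00568 h⁻¹. So the slope compares charges at one time. For this flask it gives 0.00514 h⁻¹, and so my own figure of 14.3 %.

The forecast differs from that figure: it says 15 %, picks north-east and expects 15.5 % after west, the last with this reading of the runs: “A reaction limited by L transfer would give the same molar G in both runs, so this one is not transfer-limited.”

The flask gives 15.3 %; north-east gains 12 points, west 0.12 points, leaving 15.4 %.

    J + G → Q (k = 0.0120 L mol⁻¹ h⁻¹)
    L ⇌ J, rate k2*(csat - [J]) (kL = 4.20 h⁻¹)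
    X + G → Z (k = 0.100 L mol⁻¹ h⁻¹)
    X ⇌ D (K = 1.10, k = 0.0990 h⁻¹)
    X + J → G (k = 0.170 L mol⁻¹ h⁻¹)

At 30.0 h this flask makes G 2.18 times faster than it uses G up, each step taken net. This flask left longer holds 24.7 % of G at 300 h. Its result, read back through the share not yet G, is a constant of 0.00554 h⁻¹. For a neighbour flask with 1.0 M of X, read at 30 h, the charge slope gives 11.5 %, and that neighbour holds 10.5 %.

The data are calculated for an exercise; the scatter is artificial.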